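Ring A (C4a, C5, C6, C7, C8, C8a) is a fully differentiated phloroglucinol. Its oxygen-bearing carbons C5 (OMe), C7 (OH) and C8a (pyran O1) alternate with C4a (bonded to C4), C6 (arylacetyl) and C8 (H).
Last disconnection: the C3=C4 alkene is taken back to the chroman, so the pyran ring travels as a saturated, robust unit until the end.
Key disconnection: bonds C4a–C5 and C6–C7 of ring A. This gives the 1,1,3-trioxygenated diene C4a=C8a–C8=C7 (a dihydropyranyl bis-silyl ketene acetal with O1 and C4 already tied into the pyran) and the push–pull alkyne C5≡C6 (a β-methoxy ynone carrying the 4-methoxybenzyl ketone).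
The diene goes back through a (tetrahydropyranylidene)acetate to 6,6-dimethyl-δ-valerolactone and methyl acetate. The ynone goes back to the Weinreb amide of 4-methoxyphenylacetic acid and lithium methoxyacetylide.
Ring order: pyran ring first (as the lactone, step 1), ring A second (step 8); the anisyl ring is bought.

Key step: step 8

Remark: chromene numbering (O1, C2, C3, C4, C4a, C5 to C8, C8a) is used for every atom that ends up in the bicycle. The target has no stereocentre, so no configuration has to be set.

Step 1
Reactants: 1 5-oxohexanoic acid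
Product: 3 6,6-dimethyloxan-2-one, via 5-hydroxy-5-methylhexanoic acid 2 (not isolated)
Conditions: MeMgBr (2.2 equiv), THF, −20 °C → rt; 2 M HCl; cat. TsOH, PhMe, 60 °C
Reagents that add atoms: methylmagnesium bromide, C[Mg]Br
Why: Grignard addition followed by lactonisation: the first equivalent of MeMgBr converts the acid into an inert magnesium carboxylate, the second adds to the ketone, and the tertiary δ-hydroxy acid 2 closes to the six-membered lactone under acid catalysis.

Step 2
Reactants: 3 6,6-dimethyloxan-2-one; 4 methyl acetate
Product: 6 methyl 7-hydroxy-7-methyl-3-oxooctanoate, via lithium enolate of methyl acetate 5 (not isolated)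
Conditions: 4 (2.3 equiv), LiN(iPr)2 (2.2 equiv), THF, −78 °C; then 3, −78 → −40 °C; cold 1 M HCl
Reagents that add atoms: none
Why: Crossed Claisen condensation of an ester enolate with a lactone: 5 adds to the lactone carbonyl, the ring opens to the β-keto ester, and the second equivalent of enolate deprotonates it at once, which rules out double addition.

Step 3
Reactants: 6 methyl 7-hydroxy-7-methyl-3-oxooctanoate
Product: 8 methyl (E)-2-(6,6-dimethyloxan-2-ylidene)acetate, via lactol 7 (not isolated)
Conditions: PPTS (5 mol %), 4 Å MS, PhMe, 80 °C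
Reagents that add atoms: none
Why: Acid-catalysed cyclodehydration: the tertiary hydroxyl adds to the ketone to give lactol 7, which loses water towards the ester to form the conjugated exocyclic enol ether (E expected as the thermodynamic isomer, its geometry being erased in step 5), and since the O–CMe2 bond is already present no tertiary cation arises that the α-carbon could capture to give a carbocycle.

Step 4
Reactants: 8 methyl (E)-2-(6,6-dimethyloxan-2-ylidene)acetate
Product: 9 (E)-2-(6,6-dimethyloxan-2-ylidene)acetic acid
Conditions: LiOH (3 equiv), THF/MeOH/H2O, 50 °C; 1 M HCl to pH 4, 0 °C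
Reagents that add atoms: lithium hydroxide, [Li+].[OH-]
Why: Ester saponification, well behaved for 3-alkoxyacrylates because the vinylogous carbonate resists conjugate attack by hydroxide; acidifying only to pH 4 in the cold keeps the enol ether from being protonated and the acid from decarboxylating.

Step 5
Reactants: 9 (E)-2-(6,6-dimethyloxan-2-ylidene)acetic acid
Product: 12 bis(trimethylsilyl) ketene acetal of (6,6-dimethyl-5,6-dihydro-4H-pyran-2-yl)acetic acid, via trimethylsilyl ester 10 (not isolated), via lithium dienolate 11 (not isolated)
Conditions: LiN(iPr)2 (1.05 equiv), THF, −78 °C, TMSCl (1.1 equiv), → 0 °C; LiN(iPr)2 (1.15 equiv), −78 °C, TMSCl (1.3 equiv), → rt; pentane, filtration under Ar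
Reagents that add atoms: chlorotrimethylsilane (TMSCl), C[Si](C)(C)Cl
Why: Silyl ketene acetal formation in two deprotonation–silylation rounds: the carboxylate is O-silylated to 10, LiN(iPr)2 then removes a proton from the only γ-position (the ring CH2 next to the enol ether carbon, cis to the carbonyl group in the E isomer) as in the preparation of Brassard-type dienes, and dienolate 11 is trapped on oxygen by the oxophilic silicon electrophile.

Step 6
Reactants: 13 4-methoxyphenylacetic acid
Product: 15 N-methoxy-2-(4-methoxyphenyl)-N-methylacetamide, via acyl imidazole 14 (not isolated)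
Conditions: CDI (1.1 equiv), CH2Cl2, rt; MeNHOMe·HCl (1.2 equiv), rt
Reagents that add atoms: N,O-dimethylhydroxylamine hydrochloride, CNOC.Cl
Why: Weinreb amide synthesis by CDI activation: acyl imidazole 14 is aminolysed by the hydroxylamine, and no other group in the molecule reacts.

Step 7
Reactants: 16 chloroacetaldehyde dimethyl acetal; 15 N-methoxy-2-(4-methoxyphenyl)-N-methylacetamide
Product: 19 4-methoxy-1-(4-methoxyphenyl)but-3-yn-2-one, via lithium methoxyacetylide 17 (not isolated), via tetrahedral lithium adduct 18 (not isolated)
Conditions: 16 (1.5 equiv), LiNEt2 (4.5 equiv, from n-BuLi and Et2NH), THF, 0 °C; 15, −78 → −30 °C; inverse quench into AcOH/THF, −78 °C, then pH 5 buffer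
Reagents that add atoms: none
Why: Weinreb ketone synthesis with an alkoxyacetylide: three equivalents of LiNEt2 strip MeOH and HCl from 16 and deprotonate the resulting methoxyacetylene to 17, its addition to 15 stops at the chelated adduct 18, and the acidic inverse quench protonates Et2NH and MeNHOMe before the ynone is released, so that they cannot add to its β-carbon.

Step 8
Reactants: 12 bis(trimethylsilyl) ketene acetal of (6,6-dimethyl-5,6-dihydro-4H-pyran-2-yl)acetic acid; 19 4-methoxy-1-(4-methoxyphenyl)but-3-yn-2-one
Product: 22 1-(7-hydroxy-5-methoxy-2,2-dimethylchroman-6-yl)-2-(4-methoxyphenyl)ethanone, via cyclohexadiene cycloadduct 20 (not isolated), via aryl trimethylsilyl ether 21 (not isolated)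
Conditions: 12 (1.5 equiv), PhMe (1 M), Ar, 0 → 60 °C; then 0.5 M HCl, THF, 0 °C
Reagents that add atoms: none
Why: Proposed new method: a 1,1,3-trioxygenated diene has not been combined with a β-alkoxy ynone, the closest known reactions being the cycloadditions of Brassard- and Chan-type silyloxy dienes to alkynones, alkynoates and quinones that give resorcinols after loss of alcohol or silanol. The three oxygens of 12 push electron density to its ring terminus C4a, which bonds to the ynone β-carbon C5, the position made electrophilic by the ketone; the resulting allenolate carbon C6 then bonds to the bis(silyloxy)carbenium carbon C7, either in one asynchronous [4+2] event or as a vinylogous Mukaiyama–Michael addition followed by ring closure. Ring A is thus closed as a six-membered carbocycle by [4+2] cycloaddition (in the stepwise limit a 6-(enolexo)-exo-trig attack of C6 on C7), and the diene reaches its s-cis form easily because the inward substituent at C4a is hydrogen. Adduct 20 holds H at C4a and two silyloxy groups at C7 across the 1,4-cyclohexadiene, so 1,4-elimination of trimethylsilanol gives 21, whereas the C5 methoxyl sits on an alkene carbon and cannot leave; dilute acid then frees the C7 phenol. The only new stereocentre (C4a of 20) is racemic and vanishes on aromatisation. The step needs regioselectivity (C4a to C5, C7 to C6) and attack through the γ-terminus rather than C8: both follow from the matched polarity of the partners, and the absence of base and Lewis acid together with a ceiling of 60 °C keeps the acidic ArCH2C=O unit from being enolised or silylated.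

Step 9
Reactants: 22 1-(7-hydroxy-5-methoxy-2,2-dimethylchroman-6-yl)-2-(4-methoxyphenyl)ethanone
Product: 23 1-(7-hydroxy-5-methoxy-2,2-dimethyl-2H-chromen-6-yl)-2-(4-methoxyphenyl)ethanone (CNP0179220.0)
Conditions: DDQ (1.2 equiv), 1,4-dioxane, 100 °C
Reagents that add atoms: none
Why: DDQ dehydrogenation of a 2,2-dimethylchroman: hydride leaves from C4 because the resulting cation is stabilised by the oxygens on C5, C7 and C8a (para-quinone methide of the C7 phenol), loss of a proton from C3 gives the C3=C4 alkene, and the other benzylic CH2 is protected by the adjacent electron-withdrawing carbonyl group.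

Compound list
1 | 5-oxohexanoic acid | CC(=O)CCCC(=O)O | starting material
2 | 5-hydroxy-5-methylhexanoic acid (formed in situ) | CC(C)(O)CCCC(=O)O | intermediate
3 | 6,6-dimethyloxan-2-one | CC1(C)CCCC(=O)O1 | intermediate
4 | methyl acetate | COC(C)=O | starting material
5 | lithium enolate of methyl acetate (formed in situ) | [Li+].C=C([O-])OC | intermediate
6 | methyl 7-hydroxy-7-methyl-3-oxooctanoate | COC(=O)CC(=O)CCCC(C)(C)O | intermediate
7 | methyl 2-(2-hydroxy-6,6-dimethyloxan-2-yl)acetate (lactol, racemic, formed in situ) | COC(=O)CC1(O)CCCC(C)(C)O1 | intermediate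
8 | methyl (E)-2-(6,6-dimethyloxan-2-ylidene)acetate | COC(=O)/C=C1\CCCC(C)(C)O1 | intermediate
9 | (E)-2-(6,6-dimethyloxan-2-ylidene)acetic acid | OC(=O)/C=C1\CCCC(C)(C)O1 | intermediate
10 | trimethylsilyl (E)-2-(6,6-dimethyloxan-2-ylidene)acetate (formed in situ) | C[Si](C)(C)OC(=O)/C=C1\CCCC(C)(C)O1 | intermediate
11 | lithium dienolate of 10 (formed in situ) | [Li+].[O-]C(O[Si](C)(C)C)=CC1=CCCC(C)(C)O1 | intermediate
12 | bis(trimethylsilyl) ketene acetal of (6,6-dimethyl-5,6-dihydro-4H-pyran-2-yl)acetic acid | C[Si](C)(C)OC(O[Si](C)(C)C)=CC1=CCCC(C)(C)O1 | intermediate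
13 | 4-methoxyphenylacetic acid | COc1ccc(CC(=O)O)cc1 | starting material
14 | 1-(imidazol-1-yl)-2-(4-methoxyphenyl)ethanone (acyl imidazole, formed in situ) | COc1ccc(CC(=O)n2ccnc2)cc1 | intermediate
15 | N-methoxy-2-(4-methoxyphenyl)-N-methylacetamide | COc1ccc(CC(=O)N(C)OC)cc1 | intermediate
16 | chloroacetaldehyde dimethyl acetal | COC(CCl)OC | starting material
17 | lithium methoxyacetylide (formed in situ) | [Li+].[C-]#COC | intermediate
18 | lithium alkoxide adduct of 17 and 15 (tetrahedral, racemic, formed in situ) | [Li+].COC#CC([O-])(Cc1ccc(OC)cc1)N(C)OC | intermediate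
19 | 4-methoxy-1-(4-methoxyphenyl)but-3-yn-2-one | COC#CC(=O)Cc1ccc(OC)cc1 | intermediate
20 | 1-[5-methoxy-2,2-dimethyl-7,7-bis(trimethylsilyloxy)-3,4,4a,7-tetrahydro-2H-chromen-6-yl]-2-(4-methoxyphenyl)ethanone (cycloadduct, racemic at C4a, formed in situ) | COC1=C(C(=O)Cc2ccc(OC)cc2)C(O[Si](C)(C)C)(O[Si](C)(C)C)C=C3OC(C)(C)CCC13 | intermediate
21 | 1-[5-methoxy-2,2-dimethyl-7-(trimethylsilyloxy)chroman-6-yl]-2-(4-methoxyphenyl)ethanone (formed in situ) | COc1ccc(CC(=O)c2c(O[Si](C)(C)C)cc3OC(C)(C)CCc3c2OC)cc1 | intermediate
22 | 1-(7-hydroxy-5-methoxy-2,2-dimethylchroman-6-yl)-2-(4-methoxyphenyl)ethanone | COc1ccc(CC(=O)c2c(O)cc3OC(C)(C)CCc3c2OC)cc1 | intermediate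
23 | 1-(7-hydroxy-5-methoxy-2,2-dimethyl-2H-chromen-6-yl)-2-(4-methoxyphenyl)ethanone | COc1ccc(CC(=O)c2c(O)cc3c(c2OC)C=CC(C)(C)O3)cc1 | target

Total step count: 9. Longest linear sequence: 7 (steps 1, 2, 3, 4, 5, 8, 9). The ynone branch (steps 6 and 7) joins at step 8.

Steps most likely to fail

1. Step 8 (the step labelled Proposed new method).
- What may go wrong: the methoxy group weakens the alkyne as an acceptor. C–C bond formation may then be slower than protonation of the ketene acetal, or silyl transfer from it, by the acidic ArCH2C=O unit.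
- Further loss channels are bonding through C8 instead of C4a, [2+2] addition across the ketene acetal double bond, and a Michael adduct that fails to close.
- Fallback: it uses known aromatic chemistry, with ring A bought instead of built. It sets out from 13 and comes back at 22.
- Friedel–Crafts acylation of 5-methoxyresorcinol with 13 in BF3·OEt2 at 85 °C should give 1-(2,4-dihydroxy-6-methoxyphenyl)-2-(4-methoxyphenyl)ethanone F1.
- The non-chelated hydroxyl para to the ketone is masked with MOMCl and iPr2NEt to give 1-[2-hydroxy-6-methoxy-4-(methoxymethoxy)phenyl]-2-(4-methoxyphenyl)ethanone F2.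
- A Mitsunobu reaction with 3-methylbut-2-en-1-ol (PPh3, DIAD) etherifies the remaining chelated hydroxyl without base. This spares the acidic methylene and gives 1-[2-methoxy-4-(methoxymethoxy)-6-(3-methylbut-2-enyloxy)phenyl]-2-(4-methoxyphenyl)ethanone F3.
- Heating in N,N-diethylaniline at about 200 °C starts the Claisen–Cope (para-Claisen) sequence. It carries the prenyl group to the carbon para to that oxygen, between the MOM ether and the methoxyl, and gives 1-[6-hydroxy-2-methoxy-4-(methoxymethoxy)-3-(3-methylbut-2-enyl)phenyl]-2-(4-methoxyphenyl)ethanone F4.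
- HCl in MeOH removes the MOM group to give 1-[4,6-dihydroxy-2-methoxy-3-(3-methylbut-2-enyl)phenyl]-2-(4-methoxyphenyl)ethanone F5.
- TsOH in warm toluene adds the only hydroxyl next to the prenyl group across the alkene in the Markovnikov sense and closes the chroman of 22.

2. Step 7.
- What may go wrong: the acetylide or residual amide base may enolise the arylacetamide. The liberated amines may add to the β-carbon of the ynone during the quench. Acid may hydrate the ynol ether.
- Fallback: carbonyl addition and oxidation replace acyl substitution. It sets out from 15 and comes back at 19.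
- LiAlH4 in THF at 0 °C reduces 15 to 4-methoxyphenylacetaldehyde F6.
- Acetylide 17, generated as in step 7, adds at −78 °C to give 4-methoxy-1-(4-methoxyphenyl)but-3-yn-2-ol F7. The amines are washed out at this stage, where no Michael acceptor is present.
- Activated MnO2 in CH2Cl2 oxidises the propargylic alcohol under neutral conditions to 19.

3. Step 5.
- What may go wrong: γ-deprotonation of the silyl ester may be incomplete, LiN(iPr)2 may attack at silicon, silylation may occur on carbon, or the bis-silyl acetal may hydrolyse during handling. Decarboxylation of the free acid made in step 4 belongs to the same weak point.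
- Fallback: a different diene is used and steps 4 and 5 are bypassed. It sets out from 8 and comes back at 22.
- Ester 8 is deprotonated directly (LiN(iPr)2, THF, −78 °C) and trapped with TMSCl to give the methyl trimethylsilyl ketene acetal of methyl (6,6-dimethyl-5,6-dihydro-4H-pyran-2-yl)acetate F8. This is the classical preparation of Brassard-type dienes.
- F8 replaces 12 in step 8 and should give the mixed-ketal cycloadduct F9, which carries one methoxy and one silyloxy group at C7.
- This ketal loses methanol to give 21, and the acid work-up of step 8 then gives 22.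

Further compounds
F1 | step 8 | 1-(2,4-dihydroxy-6-methoxyphenyl)-2-(4-methoxyphenyl)ethanone | COc1ccc(CC(=O)c2c(O)cc(O)cc2OC)cc1
F2 | step 8 | 1-[2-hydroxy-6-methoxy-4-(methoxymethoxy)phenyl]-2-(4-methoxyphenyl)ethanone | COCOc1cc(O)c(C(=O)Cc2ccc(OC)cc2)c(OC)c1
F3 | step 8 | 1-[2-methoxy-4-(methoxymethoxy)-6-(3-methylbut-2-enyloxy)phenyl]-2-(4-methoxyphenyl)ethanone | COCOc1cc(OCC=C(C)C)c(C(=O)Cc2ccc(OC)cc2)c(OC)c1
F4 | step 8 | 1-[6-hydroxy-2-methoxy-4-(methoxymethoxy)-3-(3-methylbut-2-enyl)phenyl]-2-(4-methoxyphenyl)ethanone | COCOc1cc(O)c(C(=O)Cc2ccc(OC)cc2)c(OC)c1CC=C(C)C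
F5 | step 8 | 1-[4,6-dihydroxy-2-methoxy-3-(3-methylbut-2-enyl)phenyl]-2-(4-methoxyphenyl)ethanone | COc1ccc(CC(=O)c2c(O)cc(O)c(CC=C(C)C)c2OC)cc1
F6 | step 7 | 4-methoxyphenylacetaldehyde | COc1ccc(CC=O)cc1
F7 | step 7 | 4-methoxy-1-(4-methoxyphenyl)but-3-yn-2-ol (racemic) | COC#CC(O)Cc1ccc(OC)cc1
F8 | step 5 | methyl trimethylsilyl ketene acetal of methyl (6,6-dimethyl-5,6-dihydro-4H-pyran-2-yl)acetate (E/Z mixture) | COC(O[Si](C)(C)C)=CC1=CCCC(C)(C)O1
F9 | step 5 | 1-[5,7-dimethoxy-2,2-dimethyl-7-(trimethylsilyloxy)-3,4,4a,7-tetrahydro-2H-chromen-6-yl]-2-(4-methoxyphenyl)ethanone (mixed-ketal cycloadduct, racemic) | COC1=C(C(=O)Cc2ccc(OC)cc2)C(OC)(O[Si](C)(C)C)C=C3OC(C)(C)CCC13
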